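(The earlier runs and the new flask are simulated from invented constants; scatter was added.)

**Net initiator.** Subtract the impurity from the initiator before reading any curve, taking one impurity to destroy one initiator. In the flask, c(initiator) minus c(impurity) leaves 0.740 mM, the net initiator; zeta has 0.870 mM and beta 0.480 mM.

| setting | zeta | beta | flask |
|---|---|---|---|
| free monomer | 0.050 M (fed, over 2.0 min) | 0.050 M (fed, over 2.0 min) | 0.050 M (fed, over 2.0 min) |
| initiator | 2 mol% | 2 mol% | 2 mol% |
| impurity | 0.13 mM | 0.52 mM | 0.26 mM |
| remark | run made earlier | run made earlier |  |
| time |  |  | 6.0 min |

| run | time / min | monomer in chains / % |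
|---|---|---|
| zeta | 1.50 | 8.8 |
| zeta | 2.00 | 15.0 |
| zeta | 2.50 | 21.9 |
| zeta | 3.00 | 28.1 |
| zeta | 4.00 | 33.2 |
| beta | 1.50 | 5.9 |
| beta | 2.00 | 10.6 |
| beta | 2.50 | 16.1 |
| beta | 3.00 | 20.2 |
| beta | 4.00 | 25.7 |

(each reading ± 0.5 percentage points)

- when, up to 6.0 min, the flask holds most monomer in chains
- the amount of monomer in chains, in percent of the free monomer charged, at that time

**Root rule.** With the charge of free monomer and the feed held as in these runs, try readings at a fixed time as proportional to the square root of net initiator. Zeta over beta should then be 1.35, and the readings give 1.39 at 3.00 min and 1.29 at 4.00 min.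

**Straight line.** Scaled from zeta, this reckoning puts the flask at 30.6 % at 4.00 min. The two runs gained a mean of 5.3 percentage points in the minute before that, so a constant gain reaches 41.2 % at 6.0 min.

**Weak link.** That mean belongs to 3.50 min, and in zeta and in beta the gain per minute there is lower than in the stretch before . Assuming it falls as one over time, the last stretch adds 7.5 points. By this reckoning the flask is then still rising at 6.0 min, with 38.1 %, which is lower than the straight line.

**The forecast.** It puts the peak at 3.6 min with 31 %, on the ground “Something switches on abruptly, either chain growth stopping or loss of chains”. The reckoning above differs, with no peak before 6.0 min.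

**The flask.** It holds most at 6.00 min, with 38.8 %.

    monomer in chains + living end → free monomer + living end, rate k1*[living end] as long as [monomer in chains] is above zero (k = 0.0500 /s)
    free monomer + initiator → living end + monomer in chains (k = 0.880 /M/s)
    initiator + impurity → spent initiator B (k = 470 /M/s)
    2 living end ⇌ resting dimer, settled at all times (K = 640 /M)
    free monomer + living end → monomer in chains + living end, rate k5*[living end]*[free monomer] (k = 12.0 /M/s)
    2 living end → dead end A (k = 34.0 /M/s)

**What ran.** Up to 2.00 min initiator and impurity gave 2.60 × 10⁻⁴ M of spent initiator B, leaving impurity at 0 %; by 6.00 min the flask's initiator stood at 0 %, and living end, dead end A (termination) and resting dimer, counted per initiator, made 0.740 mM against the net initiator of 0.740 mM. While living end went from 1.71 × 10⁻⁴ M at 3.00 min to 6.58 × 10⁻⁵ M at 6.00 min, monomer in chains rose from 25.3 % to 38.8 %. The neighbour flask charged with 0.030 M of free monomer has 0.340 mM of net initiator; at 6.00 min its initiator, living end, dead end A and resting dimer, counted per initiator, make 0.340 mM, and it holds 27.8 % of monomer in chains.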